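I decided to follow what E gains against G rather than the excess itself, and to reckon the two ends of the run separately.

| flask | Q | J | D | L | remark | time |
|---|---|---|---|---|---|---|
| alder | 0.038 M | 0.038 M | 11 mM (held) | 8.6 mM | run made earlier |  |
| maple | 0.029 M | 0.029 M | 11 mM (held) | 8.6 mM | run made earlier |  |
| beta | 0.057 M | 0.057 M | 11 mM (held) | 12 mM |  | 6.0 h |
| epsilon | 0.057 M | 0.057 M | 11 mM (held) | 8.6 mM |  | 10 h |

| run | time / h | G / % | E / % |
|---|---|---|---|
| alder | 0.500 | 7.2 | 0.2 |
| alder | 1.00 | 14.8 | 0.3 |
| alder | 2.50 | 32.7 | 0.2 |
| alder | 6.00 | 60.6 | 1.5 |
| maple | 1.50 | 21.2 | 0.3 |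
| maple | 3.00 | 38.4 | 0.5 |
| maple | 5.00 | 54.7 | 0.9 |
| maple | 6.00 | 61.6 | 1.3 |

(standard deviation of a reading: 0.3 percentage points)

- which one finishes higher in excess of G over E ("neither" within 2 percentage points) (beta / epsilon / neither)
- excess of G over E at the end, beta
- excess of G over E at the end, epsilon

- Z is single-handed; Q and J are mirror images of each other, charged as a racemate, each of them at the stated concentration
- at the start none of D is in solution
- an excess is the difference of the two amounts in percent of their sum
- an excess is below zero if the other one leads
- no earlier run changes the charge of L; that part of a forecast is a guess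
- the handed part of Z does not stay in what it makes, so the products of the two hands are mirror images too

First the clock. Conversion, G plus E, averaged 62.5% in alder and maple at 6.00 h, although their charges differ. Read as a pseudo-first-order decay, that gave a rate constant of 0.163 h⁻¹, so a time constant of 6.12 h. So I put beta, stopped at 6.0 h, at that same conversion, guessing about its extra L, and epsilon at 80.5% by 10 h.

Next the products. At 6.00 h the two runs together held a ratio s of E to G of 0.0229. The excess is one minus s over one plus s, so I took 95.5% for beta.

The weak link was carrying s unchanged to epsilon, since the same ratio, taken over alder at 2.50 h and maple at 3.00 h together, had read only 0.00985. So I reforged it from the stretch of each run between those readings and 6.00 h. Together they gave 0.0411, the marginal leak m: the E gained per G gained over that stretch. This reading is more than s, but with a scatter of 0.3 percentage points on each of its E readings it is good only to about 0.0117. Applied to epsilon's further product, it put E at 2.11% and the excess at 94.8%. The gap of 0.76 points is less than the margin of 2 points, so I committed to neither.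

The forecast chose beta, with 95.5% (93.5% to 97%) for beta and 93.2% (90.5% to 95%) for epsilon, on the ground of “slow product racemisation or another time-linked leak”. Its epsilon lay below mine.

The flask gave neither, with beta at 95.3% and epsilon at 94.8%.

    Q + L ⇌ J + L, rate k1*[L]*[Q] forward; the back reaction follows from the equilibrium constant (k = 65.0 L mol⁻¹ h⁻¹)
    2 L ⇌ X, settled at all times (K = 44.0 L mol⁻¹)
    Z + Q → G (k = 40.4 L mol⁻¹ h⁻¹)
    Z + J → E (k = 0.729 L mol⁻¹ h⁻¹)
    D ⇌ Z, rate k5*(csat - [Z]) (kL = 7.61 h⁻¹)

Stepping m from epsilon's E of 1.32% at 5.00 h across the G gained by 10.0 h gave E 2.33%, so an excess of 94.1%, against the simulated 94.8%. The neighbour is beta read at 2.5 h, with G 31.8%, E 0.710% and an excess of 95.6%. The same step forward to 6.00 h gave E 1.89% and an excess of 93.9%, where beta stood at E 1.46% and 95.3%.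

The data were computed for substances that don't exist, noise included.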